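**Retrosynthetic overview**
1. Hypercalin B ⇒ C6–CH2 bond by reductive Knoevenagel alkylation: gem-diprenyl benzoylphloroglucinol trione + cis-β-hydroxy cyclopentanecarbaldehyde. The trione comes from dearomatising double prenylation of 2,4,6-trihydroxybenzophenone (both six-membered rings are bought).
2. Hydroxy aldehyde ⇒ 1,3-diol ⇒ cis-fused bicyclic β-lactone (redox adjustment only).
3. Key step: β-lactone ⇒ acyclic (S)-1,6-keto acid by aldol-lactonisation. The cyclopentane and the β-lactone close in one operation, and both new stereocentres (one quaternary) are set from the single carvone-derived centre.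
4. Keto acid ⇒ (S)-carvone by reductive α-hydroxylation and α-ketol cleavage (the carvone ring is opened).
5. Ring order: cyclopentane and β-lactone together, then the β-lactone is opened reductively; no further ring is formed.

Assumption: (S)-(+)-carvone and 2,4,6-trihydroxybenzophenone are taken as catalogue compounds; compound numbers follow the forward route.

**Step 1**
Reactants: 1 (S)-(+)-carvone
Product: 3 (2RS,5S)-2-hydroxy-2-methyl-5-(prop-1-en-2-yl)cyclohexan-1-one, via α-hydroperoxy ketone 2 (not isolated)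
Conditions: Mn(dpm)3 (3 mol%), PhSiH3, O2 (1 atm), iPrOH, 0 °C; then P(OEt)3
Reagents that add atoms: dioxygen, O=O (one O stays as the hydroxyl oxygen)
Why: Mukaiyama-type reductive α-hydroxylation of an enone, in which Mn–H hydrogen-atom transfer to the β-carbon, O2 capture of the α-keto radical and P(OEt)3 reduction of the hydroperoxide give the α-ketol, the isolated isopropenyl group reacting much more slowly, the new C2 centre being irrelevant (destroyed in step 2) and C5 untouched.

**Step 2**
Reactants: 3 (2RS,5S)-2-hydroxy-2-methyl-5-(prop-1-en-2-yl)cyclohexan-1-one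
Product: 4 (3S)-6-oxo-3-(prop-1-en-2-yl)heptanoic acid
Conditions: H5IO6, THF–H2O, 0 °C → rt
Reagents that add atoms: water, O (the new carboxyl oxygen, delivered through the periodate ester of the ketone hydrate); orthoperiodic acid, OI(=O)(O)(O)(O)O
Why: Periodate (Malaprade-type) cleavage of the α-ketol turns the carbinol carbon into the methyl ketone and the carbonyl carbon into the carboxylic acid, leaves the 1,1-disubstituted alkene alone and does not touch the stereocentre.

**Step 3 (key step)**
Reactants: 4 (3S)-6-oxo-3-(prop-1-en-2-yl)heptanoic acid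
Product: 7 (1R,2S,5S)-5-methyl-2-(prop-1-en-2-yl)-6-oxabicyclo[3.2.0]heptan-7-one, via mixed tosyl anhydride 5 (not isolated), via acylpyridinium tosylate 6 (not isolated)
Conditions: TsCl (1.3 equiv), 4-pyrrolidinopyridine (1.5 equiv), iPr2NEt (4 equiv), CH2Cl2, 0 °C → rt
Reagents that add atoms: none
Why: Nucleophile-catalysed aldol-lactonisation (NCAL) of a 1,6-keto acid, in which the acylpyridinium is deprotonated to an ammonium enolate that adds to the methyl ketone and the tertiary alkoxide then closes the β-lactone with release of the catalyst, so cyclopentane and oxetanone form together; the cis fusion is enforced by the four-membered ring, and the isopropenyl group ends up trans to the lactone carbonyl because the allylic C–H eclipses the enolate (A1,3 strain) and the ketone approaches anti to isopropenyl, which fixes C1 (R) and the quaternary C5 (S) from the carvone-derived centre.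

**Step 4**
Reactants: 7 (1R,2S,5S)-5-methyl-2-(prop-1-en-2-yl)-6-oxabicyclo[3.2.0]heptan-7-one
Product: 8 (1S,2S,3S)-2-(hydroxymethyl)-1-methyl-3-(prop-1-en-2-yl)cyclopentan-1-ol
Conditions: LiAlH4, THF, 0 °C; aqueous NaOH work-up
Reagents that add atoms: none
Why: Hydride reduction of the strained lactone with acyl C–O cleavage gives the 1,3-diol without touching any stereocentre or the alkene.

**Step 5**
Reactants: 8 (1S,2S,3S)-2-(hydroxymethyl)-1-methyl-3-(prop-1-en-2-yl)cyclopentan-1-ol
Product: 9 (1R,2S,5S)-2-hydroxy-2-methyl-5-(prop-1-en-2-yl)cyclopentane-1-carbaldehyde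
Conditions: TEMPO (10 mol%), PhI(OAc)2, CH2Cl2, rt; used crude
Reagents that add atoms: none
Why: TEMPO/PhI(OAc)2 (oxoammonium) oxidation is selective for the primary over the tertiary alcohol, stops at the aldehyde without water, and its base-free medium avoids retro-aldol, β-elimination and α-epimerisation (the required arrangement, CHO trans to both CH3 and isopropenyl, is in any case the more stable C1 epimer).

**Step 6**
Reactants: 10 2,4,6-trihydroxybenzophenone; 11 prenyl bromide (1-bromo-3-methylbut-2-ene)
Product: 13 2-benzoyl-3,5-dihydroxy-4,4-bis(3-methylbut-2-en-1-yl)cyclohexa-2,5-dien-1-one, via monoprenyl benzophenone 12 (not isolated)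
Conditions: NaOMe (2.2 equiv), 11 (2.2 equiv), MeOH, 0 °C → rt; chromatography
Reagents that add atoms: none
Why: Base-mediated C-prenylation of the phloroglucinolate (alkylative dearomatisation), in which the second prenyl bromide attacks the already prenylated carbon to give the gem-diprenyl vinylogous acid, which is separated from the 3,5-diprenyl isomer by chromatography (modest yield, roughly a third, accepted on the cheapest material); no stereocentre is involved.

**Step 7**
Reactants: 9 (1R,2S,5S)-2-hydroxy-2-methyl-5-(prop-1-en-2-yl)cyclopentane-1-carbaldehyde; 13 2-benzoyl-3,5-dihydroxy-4,4-bis(3-methylbut-2-en-1-yl)cyclohexa-2,5-dien-1-one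
Product: 15 hypercalin B, via alkylidene trione 14 (not isolated)
Conditions: L-proline (20 mol%), Hantzsch ester (1.2 equiv), CH2Cl2, rt
Reagents that add atoms: none
Why: Three-component reductive alkylation (Knoevenagel condensation then Hantzsch-ester transfer hydrogenation), in which the only ring C–H of the acidic trione condenses with the aldehyde and the electrophilic alkylidene (an ortho-quinone-methide-type acceptor) is reduced in situ by hydride transfer at the exocyclic carbon, under conditions that leave the benzoyl group, the three alkenes and the tertiary alcohol untouched, create no stereocentre and keep the three cyclopentane centres set in step 3.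

**Compound list**
1 | (S)-(+)-carvone | CC1=CC[C@@H](CC1=O)C(C)=C | starting material
2 | (5S)-2-hydroperoxy-2-methyl-5-(prop-1-en-2-yl)cyclohexan-1-one (C2 epimers) | CC1(OO)CC[C@@H](CC1=O)C(C)=C | intermediate
3 | (2RS,5S)-2-hydroxy-2-methyl-5-(prop-1-en-2-yl)cyclohexan-1-one | CC1(O)CC[C@@H](CC1=O)C(C)=C | intermediate
4 | (3S)-6-oxo-3-(prop-1-en-2-yl)heptanoic acid | CC(=O)CC[C@@H](CC(O)=O)C(C)=C | intermediate
5 | (3S)-6-oxo-3-(prop-1-en-2-yl)heptanoic 4-methylbenzenesulfonic anhydride | CC(=O)CC[C@@H](CC(=O)OS(=O)(=O)c1ccc(C)cc1)C(C)=C | intermediate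
6 | 1-[(3S)-6-oxo-3-(prop-1-en-2-yl)heptanoyl]-4-(pyrrolidin-1-yl)pyridin-1-ium 4-methylbenzenesulfonate | CC(=O)CC[C@@H](CC(=O)[n+]1ccc(cc1)N1CCCC1)C(C)=C.Cc1ccc(cc1)S([O-])(=O)=O | intermediate
7 | (1R,2S,5S)-5-methyl-2-(prop-1-en-2-yl)-6-oxabicyclo[3.2.0]heptan-7-one | C=C(C)[C@H]1CC[C@]2(C)OC(=O)[C@H]12 | intermediate
8 | (1S,2S,3S)-2-(hydroxymethyl)-1-methyl-3-(prop-1-en-2-yl)cyclopentan-1-ol | C=C(C)[C@H]1CC[C@](C)(O)[C@@H]1CO | intermediate
9 | (1R,2S,5S)-2-hydroxy-2-methyl-5-(prop-1-en-2-yl)cyclopentane-1-carbaldehyde | C=C(C)[C@H]1CC[C@](C)(O)[C@@H]1C=O | intermediate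
10 | 2,4,6-trihydroxybenzophenone | O=C(c1ccccc1)c1c(O)cc(O)cc1O | starting material
11 | prenyl bromide (1-bromo-3-methylbut-2-ene) | CC(C)=CCBr | starting material
12 | 2,4,6-trihydroxy-3-(3-methylbut-2-en-1-yl)benzophenone | CC(C)=CCc1c(O)cc(O)c(C(=O)c2ccccc2)c1O | intermediate
13 | 2-benzoyl-3,5-dihydroxy-4,4-bis(3-methylbut-2-en-1-yl)cyclohexa-2,5-dien-1-one | CC(C)=CCC1(CC=C(C)C)C(O)=CC(O)=C(C(=O)c2ccccc2)C1=O | intermediate
14 | 4-benzoyl-5-hydroxy-6-{[(1R,2S,5S)-2-hydroxy-2-methyl-5-(prop-1-en-2-yl)cyclopentyl]methylidene}-2,2-bis(3-methylbut-2-en-1-yl)cyclohex-4-ene-1,3-dione | C=C(C)[C@H]1CC[C@](C)(O)[C@@H]1C=C1C(=O)C(CC=C(C)C)(CC=C(C)C)C(=O)C(C(=O)c2ccccc2)=C1O | intermediate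
15 | hypercalin B, 2-benzoyl-3,5-dihydroxy-6-{[(1R,2S,5S)-2-hydroxy-2-methyl-5-(prop-1-en-2-yl)cyclopentyl]methyl}-4,4-bis(3-methylbut-2-en-1-yl)cyclohexa-2,5-dien-1-one | C=C(C)[C@H]1CC[C@](C)(O)[C@@H]1CC1=C(O)C(CC=C(C)C)(CC=C(C)C)C(=O)C(C(=O)c2ccccc2)=C1O | target

**Totals**
Total step count: 7. Longest linear sequence: 6 steps (1 → 3 → 4 → 7 → 8 → 9 → 15; steps 1–5 and 7).

**Three steps most likely to fail**

Step 7. The α-branched β-hydroxy aldehyde 9 is sensitive to dehydration and retro-aldol under aminocatalysis, and the Knoevenagel condensation joins two hindered partners. The fallback avoids both the aldehyde and the quinone-methide-type intermediate. It sets out from diol 8: Appel iodination of the primary hydroxyl (I2, PPh3, imidazole, CH2Cl2, 0 °C) gives (1S,2R,3S)-2-(iodomethyl)-1-methyl-3-(prop-1-en-2-yl)cyclopentan-1-ol F1. SN2 C-alkylation of the sodium salt of trione 13 with this iodide (NaOMe, MeOH, 50 °C; the protic medium favours C- over O-alkylation) then comes back to the route at 15.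

Step 6. The double prenylation gives the gem-diprenyl trione 13 together with the 3,5-diprenyl isomer and over-alkylated material. The fallback reverses the order of events. It sets out from aldehyde 9 and benzophenone 10: reductive alkylation (Hantzsch ester, L-proline, EtOH, rt; 10 in excess) passes through the ortho-quinone methide 4-benzoyl-3,5-dihydroxy-6-{[(1R,2S,5S)-2-hydroxy-2-methyl-5-(prop-1-en-2-yl)cyclopentyl]methylidene}cyclohexa-2,4-dien-1-one F2 and gives (3-{[(1R,2S,5S)-2-hydroxy-2-methyl-5-(prop-1-en-2-yl)cyclopentyl]methyl}-2,4,6-trihydroxyphenyl)(phenyl)methanone F3. Double prenylation with 11 (NaOMe, MeOH, 0 °C → rt) then proceeds through the 5-prenyl compound (3-{[(1R,2S,5S)-2-hydroxy-2-methyl-5-(prop-1-en-2-yl)cyclopentyl]methyl}-2,4,6-trihydroxy-5-(3-methylbut-2-en-1-yl)phenyl)(phenyl)methanone F4 and comes back to the route at 15. With one nuclear position already occupied, the 3,5-dialkyl pattern becomes a productive intermediate, and the last prenyl group enters at the prenylated carbon, which is less hindered than the one carrying the branched cyclopentylmethyl group (lupulone-type pattern).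

Step 3. The key bis-cyclisation relies on substrate control alone for two new stereocentres, and the strained β-lactone 7 can be lost by decarboxylation or on silica. The fallback separates the aldol from the lactonisation. It sets out from keto acid 4: thioesterification (PhSH, DCC, DMAP cat., CH2Cl2) gives S-phenyl (3S)-6-oxo-3-(prop-1-en-2-yl)heptanethioate F5. A chelation-controlled soft-enolisation intramolecular aldol (MgBr2·OEt2, iPr2NEt, CH2Cl2, rt) gives S-phenyl (1R,2S,5S)-2-hydroxy-2-methyl-5-(prop-1-en-2-yl)cyclopentane-1-carbothioate F6; the magnesium chelate holds the hydroxyl and thioester cis, and the same A1,3 argument places them trans to isopropenyl. LiAlH4 reduction (THF, 0 °C) comes back to the route at diol 8.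

**Further compounds**
F1 | step 7 | (1S,2R,3S)-2-(iodomethyl)-1-methyl-3-(prop-1-en-2-yl)cyclopentan-1-ol | C=C(C)[C@H]1CC[C@](C)(O)[C@@H]1CI
F2 | step 6 | 4-benzoyl-3,5-dihydroxy-6-{[(1R,2S,5S)-2-hydroxy-2-methyl-5-(prop-1-en-2-yl)cyclopentyl]methylidene}cyclohexa-2,4-dien-1-one | C=C(C)[C@H]1CC[C@](C)(O)[C@@H]1C=C1C(=O)C=C(O)C(C(=O)c2ccccc2)=C1O
F3 | step 6 | (3-{[(1R,2S,5S)-2-hydroxy-2-methyl-5-(prop-1-en-2-yl)cyclopentyl]methyl}-2,4,6-trihydroxyphenyl)(phenyl)methanone | C=C(C)[C@H]1CC[C@](C)(O)[C@@H]1Cc1c(O)cc(O)c(C(=O)c2ccccc2)c1O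
F4 | step 6 | (3-{[(1R,2S,5S)-2-hydroxy-2-methyl-5-(prop-1-en-2-yl)cyclopentyl]methyl}-2,4,6-trihydroxy-5-(3-methylbut-2-en-1-yl)phenyl)(phenyl)methanone | C=C(C)[C@H]1CC[C@](C)(O)[C@@H]1Cc1c(O)c(CC=C(C)C)c(O)c(C(=O)c2ccccc2)c1O
F5 | step 3 | S-phenyl (3S)-6-oxo-3-(prop-1-en-2-yl)heptanethioate | CC(=O)CC[C@@H](CC(=O)Sc1ccccc1)C(C)=C
F6 | step 3 | S-phenyl (1R,2S,5S)-2-hydroxy-2-methyl-5-(prop-1-en-2-yl)cyclopentane-1-carbothioate | C=C(C)[C@H]1CC[C@](C)(O)[C@@H]1C(=O)Sc1ccccc1
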